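**Retrosynthetic overview**
1. Target ⇐ selective MnO2 oxidation of a 15-ol; ring D (C13–C16) ⇐ 5-exo vinyl-radical closure from a 2-bromoallylic carbinol placed on C8 by a lactone-enolate aldol.
2. Ring C is bought intact as an achiral 3-oxocyclohexene carboxylate (C7–C9, C11–C14); its ketone supplies first the C12=C13 radical acceptor, then the C11 carbinol.
3. Key disconnection C9–C10: a ring A spiro-epoxide (C10–C20) is reduced by titanocene to a nucleophilic tertiary radical that adds to C9 of the ene-keto ester; the freed C20 hydroxyl closes the δ-lactone.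
4. Ring A ⇐ catalytic asymmetric Diels–Alder of an (E)-enal ester (fixes C4/C5 trans) with 1-acetoxybutadiene, then reduction, silylation, redox isomerisation and carbenoid epoxidation.
5. Ring order: A (Diels–Alder) → δ-lactone fused to preformed ring C (key coupling) → D (radical cyclisation).

Atom labels C1–C20 follow ent-kaurane numbering of the target. Target descriptors: 4S,5R,8S,9S,10S,11R,13S.
Assumption: the chiral catalyst in step 2 follows its published facial model (otherwise its antipode is used), and the bromo-enal of step 8 is bought stabilised (otherwise made fresh from acrolein with Br2, then Et3N).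

**Step 1**
Reactants: 1 ethyl 2-(triphenylphosphoranylidene)propanoate; 2 2,2-dimethoxyacetaldehyde
Product: 4 ethyl (E)-2-methyl-4-oxobut-2-enoate, via dimethyl acetal 3 (not isolated)
Conditions: CH2Cl2, rt; then 1 M aq. HCl, THF, rt
Reagents that add atoms: water, O
Why: E-selective Wittig olefination with the stabilised α-methyl ylide, then acetal hydrolysis, gives the enal ester with CHO and CO2Et trans, the geometry that becomes the trans C5/C4 relationship.

**Step 2**
Reactants: 4 ethyl (E)-2-methyl-4-oxobut-2-enoate; 5 (E)-buta-1,3-dien-1-yl acetate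
Product: 6 ethyl (1S,5S,6R)-5-acetoxy-6-formyl-1-methylcyclohex-3-ene-1-carboxylate
Conditions: (S)-5-benzyl-2,2,3-trimethylimidazolidin-4-one·HCl (first-generation MacMillan catalyst, 20 mol %), MeCN/H2O 95:5, 0 °C → rt
Reagents that add atoms: none
Why: Proposed new method: the amine forms an (E)-iminium of 4 whose α-carbon Re face is shielded by the benzyl group, so the diene adds endo to the open face with its free terminus bonding to the β-carbon (quaternary C4) and its acetoxy terminus to C5, while the E-geometry of 4 fixes CH3 cis to CHO (C4 S, C5 R); the closest known reaction is the iminium-catalysed Diels–Alder of β-monosubstituted enals with 1-acetoxybutadiene.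

**Step 3**
Reactants: 6 ethyl (1S,5S,6R)-5-acetoxy-6-formyl-1-methylcyclohex-3-ene-1-carboxylate
Product: 7 (1S,5S,6S)-5,6-bis(hydroxymethyl)-5-methylcyclohex-2-en-1-ol
Conditions: LiAlH4, THF, −78 → 0 °C; aq. NaOH work-up
Reagents that add atoms: none
Why: LiAlH4 hydride reduction converts aldehyde, ester and acetate to the triol, and the α-formyl centre is reduced before it can epimerise or lose acetate.

**Step 4**
Reactants: 7 (1S,5S,6S)-5,6-bis(hydroxymethyl)-5-methylcyclohex-2-en-1-ol
Product: 8 (1S,5S,6S)-5,6-bis(tert-butyldimethylsilyloxymethyl)-5-methylcyclohex-2-en-1-ol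
Conditions: TBSCl (2.1 equiv), imidazole, DMF, 0 °C
Reagents that add atoms: tert-butyldimethylsilyl chloride (TBSCl), CC(C)(C)[Si](C)(C)Cl
Why: Corey silylation is sterically selective, the two primary hydroxyls reacting much faster than the secondary allylic hydroxyl flanked by C5.

**Step 5**
Reactants: 8 (1S,5S,6S)-5,6-bis(tert-butyldimethylsilyloxymethyl)-5-methylcyclohex-2-en-1-ol
Product: 9 (2S,3S)-2,3-bis(tert-butyldimethylsilyloxymethyl)-3-methylcyclohexan-1-one
Conditions: RuHCl(CO)(PPh3)3 (5 mol %), PhMe, 90 °C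
Reagents that add atoms: none
Why: Ruthenium-hydride redox isomerisation (hydrometalation, β-hydride elimination to the enol, tautomerisation) gives the saturated ketone under neutral conditions, so the enolisable C5 centre is not epimerised.

**Step 6**
Reactants: 9 (2S,3S)-2,3-bis(tert-butyldimethylsilyloxymethyl)-3-methylcyclohexan-1-one
Product: 10 (4S,5S)-4,5-bis(tert-butyldimethylsilyloxymethyl)-5-methyl-1-oxaspiro[2.5]octane (either spiro epimer)
Conditions: CH2I2, MeLi, THF, −78 °C → rt
Reagents that add atoms: diiodomethane, ICI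
Why: (Iodomethyl)lithium formed in situ by I/Li exchange adds to the ketone faster than it enolises it and the iodohydrin alkoxide closes to the epoxide (carbenoid homologation of Corey–Chaykovsky type), the new spiro centre being irrelevant because it becomes a planar radical.

**Step 7 (key step)**
Reactants: 10 (4S,5S)-4,5-bis(tert-butyldimethylsilyloxymethyl)-5-methyl-1-oxaspiro[2.5]octane; 11 methyl 3-oxocyclohex-1-ene-1-carboxylate
Product: 13 (4S,5R,9R,10S)-6,18-bis(tert-butyldimethylsilyloxy)-11-oxo-15,16,17-trinor-6,7-secokauran-7,20-olide (C8 epimers), via hydroxy keto ester 12 (not isolated)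
Conditions: Cp2TiCl2 (20 mol %), Zn dust, 2,4,6-collidine·HCl, THF, rt, 10 added slowly to 11 (3 equiv); then PPTS, PhMe, 60 °C
Reagents that add atoms: none
Why: Proposed new method: Cp2TiCl (trivalent titanium) opens the epoxide by single-electron transfer to a β-titanoxy tertiary C10 radical, so a normally electrophilic epoxide carbon becomes nucleophilic and adds to the normally electrophilic, unsubstituted β-carbon C9 of the mesaconate-like ene-keto ester, equatorially and anti to the C5 side chain (C10 S) with the ester-bearing C8 placed next to C20 (C9 R, also expected to be the more stable epimer of this enolisable centre), after which the α-ester radical is reduced and protonated and the C20 hydroxyl lactonises onto C7; the closest known reaction is the titanocene-mediated reductive epoxide opening/Giese addition to acrylates (Nugent–RajanBabu type).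

**Step 8**
Reactants: 13 keto spirolactone (as above); 14 2-bromoprop-2-enal
Product: 16 (4S,5R,8S,9S,10S)-8-[2-bromo-1-(triethylsilyloxy)prop-2-en-1-yl]-6,18-bis(tert-butyldimethylsilyloxy)-11-(trimethylsilyloxy)-15,16,17-trinor-6,7-secokaur-11-en-7,20-olide (carbinol epimers), via TMS enol ether 15 (not isolated)
Conditions: LiN(i-Pr)2 (1.05 equiv), TMSCl (1.05 equiv), THF, −78 °C; LiN(i-Pr)2 (1.3 equiv), −78 → −40 °C; 14, −78 °C; TESOTf, −78 → 0 °C
Reagents that add atoms: chlorotrimethylsilane (TMSCl), C[Si](C)(C)Cl; triethylsilyl trifluoromethanesulfonate (TESOTf), CC[Si](CC)(CC)OS(=O)(=O)C(F)(F)F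
Why: Kinetic enolisation at C12 with in situ silylation masks the ketone, the lactone enolate then undergoes a directed aldol addition to the aldehyde on the face syn to H9 (anti to the pseudoaxial C9–C11 bond, as in angular alkylation of fused bicyclic enolates) to set quaternary C8 (S) with a cis-fused lactone, and the aldolate is capped as its TES ether to block retro-aldol cleavage.

**Step 9**
Reactants: 16 silyl enol ether aldol product (as above)
Product: 17 (4S,5R,8S,9S,10S)-8-[2-bromo-1-(triethylsilyloxy)prop-2-en-1-yl]-6,18-bis(tert-butyldimethylsilyloxy)-11-oxo-15,16,17-trinor-6,7-secokaur-12-en-7,20-olide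
Conditions: IBX, 4-methoxypyridine N-oxide, DMSO, rt
Reagents that add atoms: none
Why: Dehydrogenation of the TMS enol ether with the IBX·N-oxide complex (a palladium-free Saegusa-type oxidation that spares the vinyl bromide) installs the C12=C13 enone regiospecifically.

**Step 10**
Reactants: 17 enone (as above)
Product: 18 (4S,5R,8S,9S,10S,11R)-8-[2-bromo-1-(triethylsilyloxy)prop-2-en-1-yl]-6,18-bis(tert-butyldimethylsilyloxy)-11-hydroxy-15,16,17-trinor-6,7-secokaur-12-en-7,20-olide
Conditions: NaBH4, CeCl3·7H2O, MeOH, −78 °C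
Reagents that add atoms: none
Why: In this Luche 1,2-reduction hydride attacks the carbonyl from the face syn to H9 because the other face is screened by the pseudoaxial C8–C7 bond, giving the 11R alcohol with OH cis to C10.

**Step 11**
Reactants: 18 bromo allylic alcohol (as above)
Product: 19 (4S,5R,8S,9S,10S,11R,13S)-6,18-bis(tert-butyldimethylsilyloxy)-11-hydroxy-15-(triethylsilyloxy)-6,7-secokaur-16-en-7,20-olide (C15 epimers)
Conditions: Bu3SnH, AIBN (cat.), PhH, 80 °C, syringe pump
Reagents that add atoms: none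
Why: In this Stork-type vinyl radical cyclisation the C16 radical adds 5-exo-trig to C13, which is possible only on the face carrying the C8 arm, so the bicyclo[3.2.1]octane and C13 (S) form with the exocyclic methylene in place.

**Step 12**
Reactants: 19 silylated bicycle (as above)
Product: 20 (4S,5R,8S,9S,10S,11R,13S)-6,11,15,18-tetrahydroxy-6,7-secokaur-16-en-7,20-olide (C15 epimers)
Conditions: HF·pyridine, THF/pyridine, 0 °C → rt
Reagents that add atoms: none
Why: Acidic fluoride desilylation removes both TBS ethers and the TES ether without the base that would cause retro-aldol cleavage of the β-hydroxy lactone.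

**Step 13**
Reactants: 20 tetraol (as above)
Product: 21 (4S,5R,8S,9S,10S,11R,13S)-6,11,18-trihydroxy-15-oxo-6,7-secokaur-16-en-7,20-olide (target)
Conditions: MnO2 (activated, excess), CH2Cl2, rt
Reagents that add atoms: none
Why: MnO2 is a chemoselective allylic oxidant, converting only the C15 alcohol (both epimers) to the α-methylene ketone and leaving the primary and the non-allylic secondary hydroxyls untouched.

**Compound list**
1 | ethyl 2-(triphenylphosphoranylidene)propanoate | CCOC(=O)C(C)=P(c1ccccc1)(c1ccccc1)c1ccccc1 | starting material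
2 | 2,2-dimethoxyacetaldehyde | COC(OC)C=O | starting material
3 | ethyl (E)-4,4-dimethoxy-2-methylbut-2-enoate | CCOC(=O)/C(C)=C/C(OC)OC | intermediate
4 | ethyl (E)-2-methyl-4-oxobut-2-enoate | CCOC(=O)/C(C)=C/C=O | intermediate
5 | (E)-buta-1,3-dien-1-yl acetate (sold as E/Z mixture; E reacts) | CC(=O)O/C=C/C=C | starting material
6 | ethyl (1S,5S,6R)-5-acetoxy-6-formyl-1-methylcyclohex-3-ene-1-carboxylate | CC(=O)O[C@H]1C=CC[C@](C)(C(=O)OCC)[C@H]1C=O | intermediate
7 | (1S,5S,6S)-5,6-bis(hydroxymethyl)-5-methylcyclohex-2-en-1-ol | O[C@H]1C=CC[C@](C)(CO)[C@H]1CO | intermediate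
8 | (1S,5S,6S)-5,6-bis(tert-butyldimethylsilyloxymethyl)-5-methylcyclohex-2-en-1-ol | O[C@H]1C=CC[C@](C)(CO[Si](C)(C)C(C)(C)C)[C@H]1CO[Si](C)(C)C(C)(C)C | intermediate
9 | (2S,3S)-2,3-bis(tert-butyldimethylsilyloxymethyl)-3-methylcyclohexan-1-one | O=C1CCC[C@](C)(CO[Si](C)(C)C(C)(C)C)[C@H]1CO[Si](C)(C)C(C)(C)C | intermediate
10 | (4S,5S)-4,5-bis(tert-butyldimethylsilyloxymethyl)-5-methyl-1-oxaspiro[2.5]octane, spiro epimers | C1OC12CCC[C@](C)(CO[Si](C)(C)C(C)(C)C)[C@H]2CO[Si](C)(C)C(C)(C)C | intermediate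
11 | methyl 3-oxocyclohex-1-ene-1-carboxylate | COC(=O)C1=CC(=O)CCC1 | starting material
12 | methyl (2R)-2-[(1S,2R,3S)-2,3-bis(tert-butyldimethylsilyloxymethyl)-1-(hydroxymethyl)-3-methylcyclohexyl]-3-oxocyclohexane-1-carboxylate, C1 epimers | OC[C@]1(CCC[C@](C)(CO[Si](C)(C)C(C)(C)C)[C@H]1CO[Si](C)(C)C(C)(C)C)[C@@H]2C(=O)CCCC2C(=O)OC | intermediate
13 | (4S,5R,9R,10S)-6,18-bis(tert-butyldimethylsilyloxy)-11-oxo-15,16,17-trinor-6,7-secokauran-7,20-olide, C8 epimers (ring A spiro at C10 to the δ-lactone C7(=O)–O–C20, fused at C8–C9 to cyclohexan-11-one) | O=C1OC[C@]2(CCC[C@](C)(CO[Si](C)(C)C(C)(C)C)[C@H]2CO[Si](C)(C)C(C)(C)C)[C@@H]3C(=O)CCCC13 | intermediate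
14 | 2-bromoprop-2-enal | C=C(Br)C=O | starting material
15 | 11-O-trimethylsilyl Δ11 enol ether of 13 (4S,5R,9R,10S) | O=C1OC[C@]2(CCC[C@](C)(CO[Si](C)(C)C(C)(C)C)[C@H]2CO[Si](C)(C)C(C)(C)C)[C@@H]3C(O[Si](C)(C)C)=CCCC13 | intermediate
16 | (4S,5R,8S,9S,10S)-8-[2-bromo-1-(triethylsilyloxy)prop-2-en-1-yl]-6,18-bis(tert-butyldimethylsilyloxy)-11-(trimethylsilyloxy)-15,16,17-trinor-6,7-secokaur-11-en-7,20-olide, carbinol epimers | O=C1OC[C@]2(CCC[C@](C)(CO[Si](C)(C)C(C)(C)C)[C@H]2CO[Si](C)(C)C(C)(C)C)[C@@H]3C(O[Si](C)(C)C)=CCC[C@]13C(O[Si](CC)(CC)CC)C(Br)=C | intermediate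
17 | (4S,5R,8S,9S,10S)-8-[2-bromo-1-(triethylsilyloxy)prop-2-en-1-yl]-6,18-bis(tert-butyldimethylsilyloxy)-11-oxo-15,16,17-trinor-6,7-secokaur-12-en-7,20-olide | O=C1OC[C@]2(CCC[C@](C)(CO[Si](C)(C)C(C)(C)C)[C@H]2CO[Si](C)(C)C(C)(C)C)[C@@H]3C(=O)C=CC[C@]13C(O[Si](CC)(CC)CC)C(Br)=C | intermediate
18 | (4S,5R,8S,9S,10S,11R)-8-[2-bromo-1-(triethylsilyloxy)prop-2-en-1-yl]-6,18-bis(tert-butyldimethylsilyloxy)-11-hydroxy-15,16,17-trinor-6,7-secokaur-12-en-7,20-olide | O=C1OC[C@]2(CCC[C@](C)(CO[Si](C)(C)C(C)(C)C)[C@H]2CO[Si](C)(C)C(C)(C)C)[C@@H]3[C@H](O)C=CC[C@]13C(O[Si](CC)(CC)CC)C(Br)=C | intermediate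
19 | (4S,5R,8S,9S,10S,11R,13S)-6,18-bis(tert-butyldimethylsilyloxy)-11-hydroxy-15-(triethylsilyloxy)-6,7-secokaur-16-en-7,20-olide, C15 epimers | C=C1C(O[Si](CC)(CC)CC)[C@]23C[C@H]1C[C@@H](O)[C@H]2[C@@]1(CCC[C@](C)(CO[Si](C)(C)C(C)(C)C)[C@H]1CO[Si](C)(C)C(C)(C)C)COC3=O | intermediate
20 | (4S,5R,8S,9S,10S,11R,13S)-6,11,15,18-tetrahydroxy-6,7-secokaur-16-en-7,20-olide, C15 epimers | C=C1C(O)[C@]23C[C@H]1C[C@@H](O)[C@H]2[C@@]1(CCC[C@](C)(CO)[C@H]1CO)COC3=O | intermediate
21 | (4S,5R,8S,9S,10S,11R,13S)-6,11,18-trihydroxy-15-oxo-6,7-secokaur-16-en-7,20-olide | C=C1C(=O)[C@]23C[C@H]1C[C@@H](O)[C@H]2[C@@]1(CCC[C@](C)(CO)[C@H]1CO)COC3=O | target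

**Totals**
Total steps: 13. Longest linear sequence: 13 (steps 1–13; 5, 11 and 14 are bought).

**Three steps most likely to fail, with fallbacks**

Step 7 (key coupling). The hindered tertiary radical may add too slowly to a β-substituted acceptor, titanocene may reduce 11, or C9 may form with the wrong configuration. The fallback sets out from 10 and comes back at 12. LiNEt2 (Et2O, reflux) isomerises epoxide 10 to the allylic alcohol [(5S,6R)-5,6-bis(tert-butyldimethylsilyloxymethyl)-5-methylcyclohex-1-en-1-yl]methanol F4. Fe(acac)3/PhSiH3 (EtOH, 60 °C) then transfers a hydrogen atom to C1 of F4, and the same C10 tertiary radical adds to C9 of 11 (metal-hydride hydrogen-atom-transfer olefin coupling). This gives hydroxy keto ester 12, which is lactonised with PPTS to 13 as in step 7.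

Step 2 (asymmetric Diels–Alder). A β,β-disubstituted enal may form its iminium slowly or give low selectivity. The fallback sets out from 4 and comes back at 7. NaClO2/NaH2PO4/2-methyl-2-butene oxidises 4 to (E)-4-ethoxy-3-methyl-4-oxobut-2-enoic acid F1. PivCl/Et3N followed by lithiated oxazolidin-2-one gives the imide ethyl (E)-2-methyl-4-oxo-4-(2-oxo-1,3-oxazolidin-3-yl)but-2-enoate F2. A two-point-binding Lewis-acid Diels–Alder of F2 with 5 under [Cu((R,R)-t-Bu-box)](SbF6)2 (antipodal ligand if required) gives ethyl (1S,5S,6R)-5-acetoxy-1-methyl-6-[(2-oxo-1,3-oxazolidin-3-yl)carbonyl]cyclohex-3-ene-1-carboxylate F3. LiAlH4 reduces imide, ester and acetate of F3 to triol 7.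

Step 8 (quaternary aldol at C8). The hindered lactone enolate may add sluggishly or the aldolate may revert. The fallback sets out from 13 and comes back at 20. The same TMS enol ether/lithium lactone enolate is alkylated irreversibly with 2,3-dibromopropene (SN2) to give the 8-(2-bromoallyl) silyl enol ether F5. IBX·4-methoxypyridine N-oxide gives the 8-(2-bromoallyl) enone F6, and NaBH4/CeCl3 gives the 8-(2-bromoallyl) 11R allylic alcohol F7. Bu3SnH/AIBN cyclises F7 to the 15-deoxy bicycle F8. SeO2/t-BuOOH hydroxylates the allylic C15 methylene of F8 to the bis-TBS 15-alcohol F9, and HF·pyridine then gives tetraol 20.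

**Further compounds**
F1 | step 2 | (E)-4-ethoxy-3-methyl-4-oxobut-2-enoic acid | CCOC(=O)/C(C)=C/C(=O)O
F2 | step 2 | ethyl (E)-2-methyl-4-oxo-4-(2-oxo-1,3-oxazolidin-3-yl)but-2-enoate | CCOC(=O)/C(C)=C/C(=O)N1CCOC1=O
F3 | step 2 | ethyl (1S,5S,6R)-5-acetoxy-1-methyl-6-[(2-oxo-1,3-oxazolidin-3-yl)carbonyl]cyclohex-3-ene-1-carboxylate | CC(=O)O[C@H]1C=CC[C@](C)(C(=O)OCC)[C@H]1C(=O)N1CCOC1=O
F4 | step 7 | [(5S,6R)-5,6-bis(tert-butyldimethylsilyloxymethyl)-5-methylcyclohex-1-en-1-yl]methanol | OCC1=CCC[C@](C)(CO[Si](C)(C)C(C)(C)C)[C@H]1CO[Si](C)(C)C(C)(C)C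
F5 | step 8 | 8-(2-bromoallyl) silyl enol ether (16 with CH2 in place of the silyloxy carbinol carbon) | O=C1OC[C@]2(CCC[C@](C)(CO[Si](C)(C)C(C)(C)C)[C@H]2CO[Si](C)(C)C(C)(C)C)[C@@H]3C(O[Si](C)(C)C)=CCC[C@]13CC(Br)=C
F6 | step 8 | 8-(2-bromoallyl) enone (15-deoxy analogue of 17) | O=C1OC[C@]2(CCC[C@](C)(CO[Si](C)(C)C(C)(C)C)[C@H]2CO[Si](C)(C)C(C)(C)C)[C@@H]3C(=O)C=CC[C@]13CC(Br)=C
F7 | step 8 | 8-(2-bromoallyl) 11R allylic alcohol (15-deoxy analogue of 18) | O=C1OC[C@]2(CCC[C@](C)(CO[Si](C)(C)C(C)(C)C)[C@H]2CO[Si](C)(C)C(C)(C)C)[C@@H]3[C@H](O)C=CC[C@]13CC(Br)=C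
F8 | step 8 | 15-deoxy bicycle: 6,18-bis(tert-butyldimethylsilyloxy)-11-hydroxy-6,7-secokaur-16-en-7,20-olide | C=C1C[C@]23C[C@H]1C[C@@H](O)[C@H]2[C@@]1(CCC[C@](C)(CO[Si](C)(C)C(C)(C)C)[C@H]1CO[Si](C)(C)C(C)(C)C)COC3=O
F9 | step 8 | bis-TBS 15-alcohol: 6,18-bis(tert-butyldimethylsilyloxy)-11,15-dihydroxy-6,7-secokaur-16-en-7,20-olide, C15 epimers | C=C1C(O)[C@]23C[C@H]1C[C@@H](O)[C@H]2[C@@]1(CCC[C@](C)(CO[Si](C)(C)C(C)(C)C)[C@H]1CO[Si](C)(C)C(C)(C)C)COC3=O
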